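## Analysis of the target

Target 30 is a cyclohex-2-enone fused to an oxirane (a 7-oxabicyclo[4.1.0]hept-3-en-2-one). The ring is numbered from the ketone C1 through the alkene C2=C3 (C2 carries the acetoxymethyl carbon C7) and the carbinol C4 to the oxirane carbons C5 and C6; the fifteen-carbon chain on C5 is numbered from its carbinol carbon C1' through the (2'E)- and (6'E)-trisubstituted alkenes to the terminal isopropylidene. There are four stereocentres, C4 (S), C5 (R), C6 (R) and C1' (S). If the face of the oxirane oxygen is called β, the C4 hydroxyl and the C5–C1' bond are α, so the hydroxyl is trans to the epoxide and cis to the chain, while C1' lies outside the ring and must be related to the fully substituted C5 without conformational help. The sensitive groups are the epoxy ketone (hydride, carbanions, base), the 2-(acetoxymethyl)enone (an allylic acetate that can leave in an SN2' sense or migrate), two allylic alcohols, and the skipped triene with its many allylic C–H bonds. The synthesis is hard because four contiguous carbons (C4, C5, C6, C1') are oxygenated, one quaternary and one exocyclic, and because the ketone, the acetate and the triene each forbid a class of reagents that another part of the molecule needs. The strategy rests on one structural reading: the C5–O and C1'–O bonds are the two oxygens of a syn-diol of an exocyclic C5=C1' alkene whose C2' is cis to C6, and that geometry is forced if C2' is the carbonyl of a butenolide closed onto the C6 oxygen. In that butenolide the C6 oxygen is α and the new C5 hydroxyl β, the trans arrangement from which the β-epoxide can be closed with inversion at C6; the carbocycle with its C2=C3 enoate and its C4 and C6 oxygens is that of shikimic acid 1.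

## Retrosynthetic reasoning

**Late redox and acyl adjustments (30 ⇐ 29 ⇐ 28 ⇐ 27).** The two silyl ethers of 29 are removed last. The C1 ketone of 29 is made from the carbinol 28 as the final redox step, and the acetate of 28 is placed on the primary C7 hydroxyl of diol 27. Ketone and acetate would not survive the hydride and carbanion steps that build the chain, so they are introduced only after the chain is complete.

**C4'–C5' bond (26 ⇐ 25 ⇐ 22 + 24; 24 ⇐ 23).** The chain is cut between its two adjacent methylenes. This delivers ten carbons with both remaining alkenes already set from geranyl bromide 23, and a sulfonyl-stabilised carbanion of 24 reacts at its α-carbon without allylic transposition. A cut at an alkene would demand a stereoselective trisubstituted olefination late in the route. Forward, the anion of 24 is alkylated by the allylic bromide 22 and the sulfonyl group of 25 is removed reductively.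

**C1–O bond (19 ⇐ 18).** Shikimic acid has no oxygen at C1, so this bond is made by allylic hydroxylation of the ring methylene. It must precede attachment of 24, because the triene offers many competing allylic positions. It must follow reduction of C7, because the ring alkene is an unreactive enoate until then. The carbinol is carried as the silyl ether 20 and oxidised only in 29.

**C6–O epoxide bond (18 ⇐ 16 via 17).** The oxirane is opened at C6 to a C5 hydroxyl and a C6 sulfonate. The forward step is an internal displacement with inversion at C6. It needs the C5 and C6 oxygens trans, which is exactly what the lactone-tethered key step leaves behind.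

**C2'=C3' alkene (15 ⇐ 13 + 14; 13 ⇐ 12).** The lactone carbonyl C2' becomes the alkene carbon through lactol 13 and a stabilised ylide 14 that brings C3', its methyl and C4'. A stabilised α-methyl ylide is the reliable way to an (E)-trisubstituted alkene, and the same reduction that gives the lactol takes the C7 ester to the alcohol. Opening the lactone also frees the C6 hydroxyl for the epoxide closure.

**C5–O and C1'–O bonds (11 ⇐ 10), the key disconnection.** Both oxygens are removed to give the fused butenolide 10. The lactone locks C2' cis to C6, so a suprafacial addition can give only one C5/C1' relation, and the ring fusion together with the α-C4 silyl ether leaves one face open. Two stereocentres, one quaternary and one exocyclic, are thus set in one step.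

**C5=C1' bond (10 ⇐ 9 ⇐ 8 ⇐ 6 + 7).** The butenolide alkene is cut to a C5 ketone and a phosphonoacetate on the C6 oxygen. The ester from 7 both differentiates the C6 hydroxyl of diol 6 from the C5 hydroxyl and supplies C1' and C2'. The forward step is an intramolecular Horner–Wadsworth–Emmons reaction.

**C4 configuration and hydroxyl differentiation (6 ⇐ 5 ⇐ 4 ⇐ 3 ⇐ 2 ⇐ 1).** Shikimic acid 1 has the C4 hydroxyl on the wrong (β) face. Masking the trans C5/C6 diol as a diacetal (2) leaves only the allylic C4 hydroxyl, which is inverted by a Mitsunobu reaction (3, 4) and silylated (5) before the diol is released (6).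

## Alternatives that were turned down

Alternative 1: The ring would be cut at C3–C4 and closed from the open-chain (Z)-iodoalkene epoxy aldehyde A2, in which the C1 oxygen (as a p-methoxybenzyl ether), the epoxide, the silylated C1' carbinol, the acetate and the whole chain are already present. CrCl2 with catalytic NiCl2 would convert the C3–I bond into an alkenylchromium species that adds to the C4 aldehyde and gives the epoxycyclohexenol A1. In its favour, the reagent pair is chemoselective for aldehydes and tolerates epoxide, silyl ether and triene. It is stronger than the chosen route on two points: C1 is oxygenated from the start, so no C–H oxidation is needed, and the chain is carried in convergently. Against it, the C4 carbinol is created in the ring closure next to the quaternary C5, with only weak 1,2-induction to decide its configuration. The zerovalent nickel that mediates the halide activation can also ionise the allylic acetate on C2. A2 itself needs four stereocentres, a trisubstituted epoxide bearing an aldehyde and a Z-trisubstituted iodoalkene to be assembled by acyclic stereocontrol. The chosen route is longer in linear steps, but it takes C4 from the chiral pool by an SN2 inversion of fixed outcome and sets C5 and C1' by one substrate-controlled event on a preformed ring.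

Alternative 2: The carbocycle would be made by a [4+2] cycloaddition that forms C4–C5 and C1–C6 between the 2-silyloxyfuran A4 and the chiral 4-substituted 1,3-dioxol-2-one A5. The oxygen bridge would then open at the silyl ketal carbon to release the C1 ketone and the C4 hydroxyl in the carbonate A3. This is the shortest plan and clearly stronger in step and redox economy: ring, ketone, C4 hydroxyl and both C5/C6 oxygens arrive in one operation. Against it, the dienophile is an enediol carbonate, neither electron-poor nor unhindered (it is trisubstituted and α-branched), and furans are reluctant, reversible dienes that prefer vinylogous addition pathways. The step would need three selectivities at once: regiochemistry (substituted carbon next to C4), endo/exo (which fixes the C4 hydroxyl relative to the carbonate) and π-facial control from the exocyclic C1' alone. Heating would also be required, with the triene in place. The adduct A3 carries the C5 and C6 oxygens cis, so reaching the epoxide would need a net double inversion at C6 next to a ketone. The chosen route gives up brevity for a key step in which every selectivity has a structural cause.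

Alternative 3: The ring would be cut at C1–C2 and closed by an intramolecular Morita–Baylis–Hillman reaction of the open-chain γ-silyloxy enoate epoxy aldehyde A7. PMe3 would add to C3, the C2 enolate would attack the C1 aldehyde, and loss of the phosphine would restore C2=C3 in the cyclohexenol A6. In its favour, the C1 oxygen comes with the ring closure (again stronger than a late C–H oxidation), the conditions are mild and metal-free, and C7 sits at the ester level as in the chosen route. Against it, β-substituted acrylates are poor acceptors, and here the β-carbon is flanked by a silyloxy-bearing, fully substituted neighbour. The nucleophilic phosphine can open the epoxide or trigger loss of the γ-silyloxy group from the phosphonium intermediate. A7 needs C4, C5, C6 and C1' set in an acyclic array. The product still requires the same ester-to-acetoxymethyl and carbinol-to-ketone ordering as the chosen route, without the benefit of a ring taken from the chiral pool.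

Key step: step 9

## Remarks on the chemistry

- Target numbering (C1–C7, C1'–C12') is used for all compounds. Shikimate C1, C2, C3, C4, C5, C6 and its carboxyl carbon correspond to C2, C3, C4, C5, C6, C1 and C7. β is the face of the epoxide oxygen in 30; α is the opposite face.
- The C4 silyl ether is carried as tert-butyldiphenylsilyl (TBDPS), because it must survive the aqueous acid of step 5. TBS = tert-butyldimethylsilyl, TES = triethylsilyl, dppp = 1,3-bis(diphenylphosphino)propane.
- Assumption: C1 in 19–28 and C5' in 25 are carried as epimer mixtures and 13 as an anomer mixture. None of these centres is in the target, so their SMILES leave them undefined.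

## Route

Step 1
Reactants: 1 (−)-shikimic acid
Product: 2 methyl shikimate C5,C6-O-(2S,3S)-2,3-dimethoxybutane-2,3-diyl diacetal (C4–OH β, free)
Conditions: butane-2,3-dione, HC(OMe)3, MeOH, camphorsulfonic acid (cat.), reflux
Reagents that add atoms: methanol, CO; butane-2,3-dione, CC(=O)C(C)=O
Why: Fischer esterification and thermodynamic diacetal formation; only the trans-diequatorial C5/C6 diol can form the trans-fused dioxane with both methoxy groups axial (anomeric effect), so the allylic C4 hydroxyl stays free and no ring stereocentre is touched.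

Step 2
Reactants: 2 methyl shikimate C5,C6-diacetal
Product: 3 C4-epimeric 4-nitrobenzoate of 2 (C4–O α)
Conditions: 4-O2NC6H4CO2H, PPh3, diisopropyl azodicarboxylate, THF, 0 °C → rt
Reagents that add atoms: 4-nitrobenzoic acid, OC(=O)c1ccc(cc1)[N+](=O)[O-]
Why: Mitsunobu reaction; the alkoxyphosphonium of the only free (allylic) hydroxyl is displaced by carboxylate in an SN2 step, which inverts C4 from β to α. The diacetal removes any neighbouring hydroxyl that could close an epoxide instead.

Step 3
Reactants: 3 C4-epimeric 4-nitrobenzoate
Product: 4 methyl C4-epi-shikimate C5,C6-diacetal (C4–OH α)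
Conditions: K2CO3, MeOH, 0 °C
Reagents that add atoms: none
Why: base-catalysed methanolysis of the activated aryl ester; exchange at the methyl ester is degenerate, the diacetal is base-stable and C4 is not touched.

Step 4
Reactants: 4 methyl C4-epi-shikimate C5,C6-diacetal
Product: 5 C4 TBDPS ether of 4
Conditions: t-BuPh2SiCl, imidazole, DMF, rt
Reagents that add atoms: tert-butyldiphenylsilyl chloride, CC(C)(C)[Si](Cl)(c1ccccc1)c1ccccc1
Why: standard silylation of a secondary allylic alcohol; the TBDPS group is chosen because it resists aqueous acid yet is cleaved by fluoride at the end.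

Step 5
Reactants: 5 C4 TBDPS ether
Product: 6 diol methyl ester (C4–OTBDPS α, C5–OH β, C6–OH α)
Conditions: CF3CO2H/H2O (9:1), CH2Cl2, 0 °C
Reagents that add atoms: none
Why: acid-catalysed hydrolysis of the diacetal; the TBDPS ether is stable to brief aqueous acid and the conjugated ester disfavours ionisation at the allylic C4.

Step 6
Reactants: 6 diol methyl ester; 7 diethylphosphonoacetic acid
Product: 8 C6 (diethylphosphono)acetate of 6 (C5–OH free)
Conditions: dicyclohexylcarbodiimide, 4-dimethylaminopyridine (cat.), CH2Cl2, −20 → 0 °C
Reagents that add atoms: none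
Why: Steglich esterification; the C5 hydroxyl is flanked by the bulky C4 silyl ether and the C6 oxygen, whereas the C6 hydroxyl adjoins only the C1 methylene, so acylation should occur at C6, in line with the low reactivity of the central hydroxyl of shikimates.

Step 7
Reactants: 8 C6 phosphonoacetate
Product: 9 C5 ketone of 8
Conditions: Dess–Martin periodinane, NaHCO3, CH2Cl2, 0 °C → rt
Reagents that add atoms: none
Why: Dess–Martin oxidation of the remaining hindered secondary alcohol under buffered, non-basic conditions, so that the acidic C4–H (α to the new ketone, γ to the enoate) is not disturbed.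

Step 8
Reactants: 9 C5 ketone
Product: 10 fused butenolide (C5=C1', C2' carbonyl on the α-C6 oxygen, C4–OTBDPS α, C7 methyl ester, C1 methylene)
Conditions: LiCl, i-Pr2NEt, MeCN, 0 °C → rt
Reagents that add atoms: none
Why: intramolecular Horner–Wadsworth–Emmons reaction under lithium-chelate (Masamune–Roush type) conditions; the lithium-bound phosphonate carbanion adds to the adjacent C5 ketone (5-exo-trig) and loses diethyl phosphate, and the five-membered ring fixes C2' cis to C6. The weak amine base is chosen because C4–H is acidic.

Step 9
Reactants: 10 fused butenolide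
Product: 11 cis-fused dihydroxy lactone (C5–OH β, C1'–OH syn to it, lactone oxygen on C6 α)
Conditions: OsO4 (5 mol %), N-methylmorpholine N-oxide, citric acid, t-BuOH/H2O (1:1), rt
Reagents that add atoms: N-methylmorpholine N-oxide, C[N+]1([O-])CCOCC1; water, O
Why: OsO4 adds across C5=C1' in a concerted [3+2] cycloaddition, the osmate ester is hydrolysed and the N-oxide returns the metal to OsO4, so both new C–O bonds arrive on one face; the closest known reaction type is the catalytic syn-dihydroxylation of α,β-unsaturated γ-lactones from their exo face. No ring is closed. C5 is controlled by the ring fusion: the butenolide plane has ring carbon C1 on one side and only C6–H on the other, so the reagent should enter from the β-face, which is also opposite the α-C4 silyl ether; this places C5–OH β and keeps the lactone cis-fused. C1' is controlled by the locked alkene geometry: the lactone holds C2' cis to C6, so suprafacial addition from the β-face can only give the C1' hydroxyl syn to C5–OH, which is the C5/C1' relation of 30. The step needs face selectivity, secured as described, and site selectivity over C2=C3. The ring alkene should be slower because it is an α-branched enoate inside the six-membered ring and is inductively deactivated by the allylic silyl ether, whereas the butenolide alkene is exocyclic to the carbocycle, has an unhindered C1'–H terminus and relieves strain on pyramidalisation. Citric acid keeps the medium slightly acidic, which speeds turnover of electron-poor osmate esters and avoids enolisation at the doubly allylic C4–H.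

Step 10
Reactants: 11 cis-fused dihydroxy lactone
Product: 12 C1' TBS ether of 11 (C5–OH free)
Conditions: t-BuMe2SiOTf, 2,6-lutidine, CH2Cl2, −78 °C
Reagents that add atoms: tert-butyldimethylsilyl trifluoromethanesulfonate, CC(C)(C)[Si](C)(C)OS(=O)(=O)C(F)(F)F
Why: silyl triflate silylation at low temperature discriminates the secondary C1' hydroxyl from the tertiary C5 hydroxyl, which must stay free for the epoxide closure.

Step 11
Reactants: 12 C1' TBS ether
Product: 13 lactol with C7 reduced to CH2OH (C5–OH free, anomer mixture)
Conditions: i-Bu2AlH (excess), CH2Cl2, −78 °C; aq. potassium sodium tartrate work-up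
Reagents that add atoms: none
Why: i-Bu2AlH reduction; the lactone stops at the aluminium hemiacetal, which gives the lactol on work-up, while the conjugated methyl ester goes through to the allylic alcohol that C7 needs anyway.

Step 12
Reactants: 13 lactol; 14 ethyl 2-(triphenylphosphoranylidene)propanoate
Product: 15 triol (2'E)-enoate (C5–OH β, C6–OH α, C7–OH, C1'–OTBS, ethyl ester at C4')
Conditions: toluene, 80 °C
Reagents that add atoms: none
Why: Wittig olefination of the lactol through its open hydroxy aldehyde; the stabilised α-methyl ylide gives the (E)-trisubstituted enoate and the reaction frees the C6 hydroxyl. The α-methyl group makes the enoate a poor acceptor for re-addition of that hydroxyl.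

Step 13
Reactants: 15 triol enoate
Product: 16 C7 TBS ether of 15
Conditions: t-BuMe2SiCl, imidazole, CH2Cl2, 0 °C
Reagents that add atoms: tert-butyldimethylsilyl chloride, CC(C)(C)[Si](C)(C)Cl
Why: steric discrimination; the primary allylic C7 hydroxyl is silylated ahead of the hindered secondary C6 and tertiary C5 hydroxyls.

Step 14
Reactants: 16 C7 TBS ether
Product: 18 β-epoxide (C5–O–C6) with chain ethyl ester, via C6 mesylate 17 (not isolated)
Conditions: MeSO2Cl, Et3N, CH2Cl2, 0 °C; then KOt-Bu, THF, −20 °C
Reagents that add atoms: methanesulfonyl chloride, CS(=O)(=O)Cl (carried by 17 only, lost again in 18)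
Why: sulfonylation of the only reactive secondary hydroxyl, then intramolecular Williamson closure (3-exo-tet); the β-C5 alkoxide attacks C6 anti to the α-mesylate, inverting C6 and giving the β-epoxide. The trans C5/C6 relation set in steps 1 and 9 provides the anti-periplanar arrangement.

Step 15
Reactants: 18 β-epoxide
Product: 19 C1 allylic alcohol of 18 (either C1 epimer)
Conditions: SeO2 (0.3 equiv), t-BuOOH, CH2Cl2, rt → 40 °C
Reagents that add atoms: tert-butyl hydroperoxide, CC(C)(C)OO
Why: Riley oxidation (ene reaction at the less substituted alkene carbon C3, then [2,3]-sigmatropic shift); endocyclic alkenes are hydroxylated within the ring at the methylene on the more substituted terminus, here C1. The chain enoate is too electron-poor to compete, and no radical is generated next to the epoxide.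

Step 16
Reactants: 19 C1 allylic alcohol
Product: 20 C1 TES ether of 19
Conditions: Et3SiOTf, 2,6-lutidine, CH2Cl2, −78 °C
Reagents that add atoms: triethylsilyl trifluoromethanesulfonate, CC[Si](CC)(CC)OS(=O)(=O)C(F)(F)F
Why: silylation of the new secondary alcohol; the TES ether is orthogonal to the C1' TBS and C4 TBDPS ethers and stands in for the ketone, which would not survive steps 17–21.

Step 17
Reactants: 20 C1 TES ether
Product: 21 C4' allylic alcohol
Conditions: i-Bu2AlH, CH2Cl2, −78 °C
Reagents that add atoms: none
Why: 1,2-reduction of the conjugated ethyl ester to the allylic alcohol; the hindered trisubstituted epoxide and the silyl ethers are inert at this temperature.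

Step 18
Reactants: 21 C4' allylic alcohol
Product: 22 C4' allylic bromide
Conditions: CBr4, PPh3, 2,6-lutidine, CH2Cl2, 0 °C
Reagents that add atoms: tetrabromomethane, BrC(Br)(Br)Br
Why: Appel bromination of a primary allylic alcohol under neutral conditions (SN2 at the unhindered CH2, no allylic transposition expected); the lutidine scavenges traces of acid.

Step 19
Reactants: 23 geranyl bromide
Product: 24 geranyl phenyl sulfone
Conditions: PhSO2Na, DMF, rt
Reagents that add atoms: sodium benzenesulfinate, [Na+].[O-]S(=O)c1ccccc1
Why: S-alkylation of the sulfinate by the primary allylic bromide (SN2), which keeps the (E)-alkene.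

Step 20
Reactants: 22 C4' allylic bromide; 24 geranyl phenyl sulfone
Product: 25 coupled C5' phenyl sulfone (C4'–C5' bond formed; epimers at C5')
Conditions: 24, n-BuLi, THF, −78 °C; then 22, −78 → −40 °C
Reagents that add atoms: none
Why: Julia-type alkylation of the α-lithiated allylic sulfone at its α-carbon; the carbanion reacts with the primary allylic bromide far faster than with the hindered epoxide or the silyl ethers, and neither trisubstituted alkene is touched.

Step 21
Reactants: 25 coupled C5' phenyl sulfone
Product: 26 fully assembled chain, tetrasilyl ether (C1–OTES, C7–OTBS, C1'–OTBS, C4–OTBDPS)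
Conditions: PdCl2(dppp) (5 mol %), LiBHEt3, THF, 0 °C
Reagents that add atoms: none
Why: palladium-catalysed reductive desulfonylation; zerovalent palladium ionises the allylic sulfone to a π-allyl complex and hydride is delivered to the less hindered terminus C5', which keeps the C6'=C7' position and geometry. Silyl ethers are not leaving groups for palladium and the epoxide is not allylic.

Step 22
Reactants: 26 tetrasilyl ether
Product: 27 C1,C7 diol (C1'–OTBS and C4–OTBDPS retained)
Conditions: HF·pyridine, pyridine, THF, 0 °C
Reagents that add atoms: none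
Why: buffered HF·pyridine cleaves the primary TBS ether and the TES ether much faster than the hindered secondary TBS ether at C1' or the TBDPS ether at C4; the pyridine buffer spares the electron-poor epoxide.

Step 23
Reactants: 27 C1,C7 diol
Product: 28 C7 acetate (C1–OH free)
Conditions: AcCl, 2,4,6-collidine, CH2Cl2, −78 °C
Reagents that add atoms: acetyl chloride, CC(=O)Cl
Why: acylation with a hindered pyridine base at low temperature is selective for the primary allylic hydroxyl over the secondary C1 hydroxyl next to the epoxide.

Step 24
Reactants: 28 C7 acetate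
Product: 29 C1 ketone (epoxy enone, C7 acetate, C1'–OTBS, C4–OTBDPS)
Conditions: Dess–Martin periodinane, NaHCO3, CH2Cl2, 0 °C
Reagents that add atoms: none
Why: Dess–Martin oxidation of the secondary allylic alcohol under neutral, buffered conditions that tolerate the epoxide, the allylic acetate and the triene; as the last redox step it keeps the ketone away from hydride and carbanions.

Step 25
Reactants: 29 C1 ketone
Product: 30 target CNP0137670.2
Conditions: n-Bu4NF, AcOH (1:1), THF, 0 °C → rt
Reagents that add atoms: none
Why: fluoride-mediated cleavage of both remaining silyl ethers; acetic acid buffering keeps the medium near neutral so that the epoxy enone and the 2-(acetoxymethyl)enone do not meet alkoxide or basic fluoride.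

## Compound list

1 | (−)-shikimic acid, (3R,4S,5R)-3,4,5-trihydroxycyclohex-1-ene-1-carboxylic acid (target numbering: C4–OH β, C5–OH β, C6–OH α) | OC(=O)C1=C[C@@H](O)[C@@H](O)[C@H](O)C1 | starting material
2 | methyl shikimate C5,C6-O-(2S,3S)-2,3-dimethoxybutane-2,3-diyl diacetal, C4–OH β | COC(=O)C1=C[C@@H](O)[C@H]2O[C@](C)(OC)[C@@](C)(OC)O[C@@H]2C1 | intermediate
3 | C4-epimeric 4-nitrobenzoate of 2 (C4–O α) | COC(=O)C1=C[C@H](OC(=O)c3ccc(cc3)[N+](=O)[O-])[C@H]2O[C@](C)(OC)[C@@](C)(OC)O[C@@H]2C1 | intermediate
4 | methyl C4-epi-shikimate C5,C6-diacetal (C4–OH α) | COC(=O)C1=C[C@H](O)[C@H]2O[C@](C)(OC)[C@@](C)(OC)O[C@@H]2C1 | intermediate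
5 | C4 tert-butyldiphenylsilyl ether of 4 | COC(=O)C1=C[C@H](O[Si](c3ccccc3)(c4ccccc4)C(C)(C)C)[C@H]2O[C@](C)(OC)[C@@](C)(OC)O[C@@H]2C1 | intermediate
6 | diol methyl ester: C4–OTBDPS α, C5–OH β, C6–OH α, C2=C3, C1 methylene | COC(=O)C1=C[C@H](O[Si](c2ccccc2)(c3ccccc3)C(C)(C)C)[C@@H](O)[C@H](O)C1 | intermediate
7 | diethylphosphonoacetic acid | OC(=O)CP(=O)(OCC)OCC | starting material
8 | C6 (diethylphosphono)acetate of 6, C5–OH free | COC(=O)C1=C[C@H](O[Si](c2ccccc2)(c3ccccc3)C(C)(C)C)[C@@H](O)[C@H](OC(=O)CP(=O)(OCC)OCC)C1 | intermediate
9 | C5 ketone of 8 | COC(=O)C1=C[C@H](O[Si](c2ccccc2)(c3ccccc3)C(C)(C)C)C(=O)[C@H](OC(=O)CP(=O)(OCC)OCC)C1 | intermediate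
10 | fused butenolide: C5=C1', C2' lactone carbonyl on α-C6 oxygen, C4–OTBDPS α, C7 methyl ester, C1 methylene | COC(=O)C1=C[C@H](O[Si](c3ccccc3)(c4ccccc4)C(C)(C)C)C2=CC(=O)O[C@@H]2C1 | intermediate
11 | cis-fused dihydroxy lactone: C5–OH β, C1'–OH syn to it, lactone oxygen on C6 α | COC(=O)C1=C[C@H](O[Si](c3ccccc3)(c4ccccc4)C(C)(C)C)[C@]2(O)[C@@H](O)C(=O)O[C@@H]2C1 | intermediate
12 | C1' tert-butyldimethylsilyl ether of 11 | COC(=O)C1=C[C@H](O[Si](c3ccccc3)(c4ccccc4)C(C)(C)C)[C@]2(O)[C@@H](O[Si](C)(C)C(C)(C)C)C(=O)O[C@@H]2C1 | intermediate
13 | lactol of 12 with C7 as CH2OH (anomer mixture) | OCC1=C[C@H](O[Si](c3ccccc3)(c4ccccc4)C(C)(C)C)[C@]2(O)[C@@H](O[Si](C)(C)C(C)(C)C)C(O)O[C@@H]2C1 | intermediate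
14 | ethyl 2-(triphenylphosphoranylidene)propanoate | CCOC(=O)C(C)=P(c1ccccc1)(c1ccccc1)c1ccccc1 | starting material
15 | triol (2'E)-enoate: C5–OH β, C6–OH α, C7–OH, (1'S)-C1'–OTBS, ethyl ester at C4' | OCC1=C[C@H](O[Si](c2ccccc2)(c3ccccc3)C(C)(C)C)[C@](O)([C@@H](O[Si](C)(C)C(C)(C)C)/C=C(\C)C(=O)OCC)[C@H](O)C1 | intermediate
16 | C7 tert-butyldimethylsilyl ether of 15 | CC(C)(C)[Si](C)(C)OCC1=C[C@H](O[Si](c2ccccc2)(c3ccccc3)C(C)(C)C)[C@](O)([C@@H](O[Si](C)(C)C(C)(C)C)/C=C(\C)C(=O)OCC)[C@H](O)C1 | intermediate
17 | C6 mesylate of 16 (not isolated) | CC(C)(C)[Si](C)(C)OCC1=C[C@H](O[Si](c2ccccc2)(c3ccccc3)C(C)(C)C)[C@](O)([C@@H](O[Si](C)(C)C(C)(C)C)/C=C(\C)C(=O)OCC)[C@H](OS(C)(=O)=O)C1 | intermediate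
18 | β-epoxide (C5–O–C6): C7–OTBS, C4–OTBDPS α, C1'–OTBS, chain ethyl (E)-enoate, C1 methylene | CC(C)(C)[Si](C)(C)OCC1=C[C@H](O[Si](c3ccccc3)(c4ccccc4)C(C)(C)C)[C@@]2([C@@H](O[Si](C)(C)C(C)(C)C)/C=C(\C)C(=O)OCC)O[C@H]2C1 | intermediate
19 | C1 allylic alcohol of 18 (C1 epimers) | CC(C)(C)[Si](C)(C)OCC1=C[C@H](O[Si](c3ccccc3)(c4ccccc4)C(C)(C)C)[C@@]2([C@@H](O[Si](C)(C)C(C)(C)C)/C=C(\C)C(=O)OCC)O[C@H]2C1O | intermediate
20 | C1 triethylsilyl ether of 19 | CC(C)(C)[Si](C)(C)OCC1=C[C@H](O[Si](c3ccccc3)(c4ccccc4)C(C)(C)C)[C@@]2([C@@H](O[Si](C)(C)C(C)(C)C)/C=C(\C)C(=O)OCC)O[C@H]2C1O[Si](CC)(CC)CC | intermediate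
21 | C4' allylic alcohol (chain (E)-CH=C(CH3)CH2OH) | CC(C)(C)[Si](C)(C)OCC1=C[C@H](O[Si](c3ccccc3)(c4ccccc4)C(C)(C)C)[C@@]2([C@@H](O[Si](C)(C)C(C)(C)C)/C=C(\C)CO)O[C@H]2C1O[Si](CC)(CC)CC | intermediate
22 | C4' allylic bromide | CC(C)(C)[Si](C)(C)OCC1=C[C@H](O[Si](c3ccccc3)(c4ccccc4)C(C)(C)C)[C@@]2([C@@H](O[Si](C)(C)C(C)(C)C)/C=C(\C)CBr)O[C@H]2C1O[Si](CC)(CC)CC | intermediate
23 | geranyl bromide, (2E)-1-bromo-3,7-dimethylocta-2,6-diene | BrC/C=C(\C)CCC=C(C)C | starting material
24 | geranyl phenyl sulfone | O=S(=O)(C/C=C(\C)CCC=C(C)C)c1ccccc1 | intermediate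
25 | coupled C5' phenyl sulfone (epimers at C5' and C1) | CC(C)(C)[Si](C)(C)OCC1=C[C@H](O[Si](c3ccccc3)(c4ccccc4)C(C)(C)C)[C@@]2([C@@H](O[Si](C)(C)C(C)(C)C)/C=C(\C)CC(S(=O)(=O)c5ccccc5)/C=C(\C)CCC=C(C)C)O[C@H]2C1O[Si](CC)(CC)CC | intermediate
26 | full (2'E,6'E)-chain, tetrasilyl ether: C1–OTES, C7–OTBS, C1'–OTBS, C4–OTBDPS | CC(C)(C)[Si](C)(C)OCC1=C[C@H](O[Si](c3ccccc3)(c4ccccc4)C(C)(C)C)[C@@]2([C@@H](O[Si](C)(C)C(C)(C)C)/C=C(\C)CC/C=C(\C)CCC=C(C)C)O[C@H]2C1O[Si](CC)(CC)CC | intermediate
27 | C1,C7 diol (C1'–OTBS, C4–OTBDPS) | OCC1=C[C@H](O[Si](c3ccccc3)(c4ccccc4)C(C)(C)C)[C@@]2([C@@H](O[Si](C)(C)C(C)(C)C)/C=C(\C)CC/C=C(\C)CCC=C(C)C)O[C@H]2C1O | intermediate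
28 | C7 acetate with free C1–OH | CC(=O)OCC1=C[C@H](O[Si](c3ccccc3)(c4ccccc4)C(C)(C)C)[C@@]2([C@@H](O[Si](C)(C)C(C)(C)C)/C=C(\C)CC/C=C(\C)CCC=C(C)C)O[C@H]2C1O | intermediate
29 | C1 ketone: epoxy enone, C7 acetate, C1'–OTBS, C4–OTBDPS | CC(=O)OCC1=C[C@H](O[Si](c3ccccc3)(c4ccccc4)C(C)(C)C)[C@@]2([C@@H](O[Si](C)(C)C(C)(C)C)/C=C(\C)CC/C=C(\C)CCC=C(C)C)O[C@H]2C1=O | intermediate
30 | CNP0137670.2: (4S,5R,6R)-2-(acetoxymethyl)-5,6-epoxy-4-hydroxy-5-[(1'S,2'E,6'E)-1'-hydroxy-3',7',11'-trimethyldodeca-2',6',10'-trienyl]cyclohex-2-enone | CC(=O)OCC1=C[C@H](O)[C@@]2([C@@H](O)/C=C(\C)CC/C=C(\C)CCC=C(C)C)O[C@H]2C1=O | target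

## Step count and least certain steps

Total: 25 steps. Longest linear sequence: 24 steps (1 → 30 through steps 1–18 and 20–25); step 19 prepares the branch 24.

**Step 9 (key step).** The most likely failure is loss of site selectivity: both alkenes of 10 are trisubstituted enoates, and osmylation of the ring C2=C3 bond from its open β-face could compete. Slow hydrolysis of the hindered tertiary osmate could also lengthen the reaction and favour over-oxidation. Fallback: mask the ring enoate first. From 10, conjugate addition of thiophenol (catalytic Et3N) at C3 would give the C3 phenylthio adduct F1. OsO4 with excess N-oxide would then dihydroxylate the only remaining alkene from the same β-face and oxidise sulfur to the sulfone, giving the dihydroxy sulfone F2. 1,8-Diazabicyclo[5.4.0]undec-7-ene would eliminate benzenesulfinate (E1cB through the ester α-carbon C2) and restore C2=C3, returning to 11.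

**Step 15.** The ene step may be too slow on an alkene that carries two allylic oxygen substituents and a crowded C3. Oxidation may also divert to the silyloxymethyl carbon C7, or the selenous acid formed may open the epoxide. Fallback: replace the ene pathway by an oxo-chromium oxidation followed by reduction. From 18, CrO3 with 3,5-dimethylpyrazole (CH2Cl2, −20 °C) would give the C1 enone F3 directly, and NaBH4 with CeCl3·7H2O (Luche reduction) would return the allylic alcohol 19.

**Step 8.** C4–H of ketone 9 is α to the ketone and γ to the enoate. Soft enolisation by LiCl and amine could shift C2=C3 into conjugation with the ketone or epimerise C4 faster than the ring closes. Fallback: use a phosphonium ylide, which forms at near-neutral pH. From 6, bromoacetyl bromide and pyridine would give the C6 bromoacetate F4, Dess–Martin oxidation the keto bromoacetate F5, and PPh3 the phosphonium bromide F6. Aqueous NaHCO3 in a two-phase system would liberate the ylide, whose intramolecular Wittig reaction returns to 10.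

**Step 21.** LiBHEt3 is a strong nucleophilic hydride and could open the epoxide at C6. Hydride delivery to the wrong terminus of the π-allyl complex would move the C6'=C7' alkene. Fallback: form C4'–C5' without a sulfone. Geranyl chloride F7 and activated barium (BaI2 reduced with lithium biphenylide) would give geranylbarium chloride F8, a reagent class that couples with allylic bromides at the α-carbon of both partners at −78 °C. With 22 this would give 26 directly, replacing steps 19–21.

**Step 12.** The lactol of 13 is hindered (its aldehyde carbon is neopentyl-like), so olefination may be slow. During a long heating period the freed C6 hydroxyl may add back to the enoate (oxa-Michael closure to a tetrahydrofuran), or the open β-hydroxy aldehyde may fragment by retro-aldol cleavage of C5–C1'. Fallback: open the lactone before any enoate exists. From 12, MeNHOMe·HCl with AlMe3 would give the Weinreb amide F9 with a free C6 hydroxyl. Mesylation would give the mesylate F10, and KOt-Bu would close it to the epoxy amide F11. i-Bu2AlH would reduce the amide to the aldehyde and the C7 ester to the alcohol, giving the epoxy aldehyde F12. Wittig reaction with 14 would give the epoxy enoate F13, and silylation of its C7 hydroxyl returns to 18. In this order neither a free C6 hydroxyl nor a free C5 alkoxide is present once the enoate exists.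

## Further compounds

F1 | step 9 | C3 phenylthio adduct of butenolide 10 (C2, C3 epimers) | COC(=O)C1C(Sc5ccccc5)[C@H](O[Si](c3ccccc3)(c4ccccc4)C(C)(C)C)C2=CC(=O)O[C@@H]2C1
F2 | step 9 | cis-fused dihydroxy lactone carrying a C3 phenylsulfonyl group | COC(=O)C1C(S(=O)(=O)c5ccccc5)[C@H](O[Si](c3ccccc3)(c4ccccc4)C(C)(C)C)[C@]2(O)[C@@H](O)C(=O)O[C@@H]2C1
F3 | step 15 | C1 enone corresponding to 19 | CC(C)(C)[Si](C)(C)OCC1=C[C@H](O[Si](c3ccccc3)(c4ccccc4)C(C)(C)C)[C@@]2([C@@H](O[Si](C)(C)C(C)(C)C)/C=C(\C)C(=O)OCC)O[C@H]2C1=O
F4 | step 8 | C6 bromoacetate of diol 6 | COC(=O)C1=C[C@H](O[Si](c2ccccc2)(c3ccccc3)C(C)(C)C)[C@@H](O)[C@H](OC(=O)CBr)C1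
F5 | step 8 | C5 ketone of F4 | COC(=O)C1=C[C@H](O[Si](c2ccccc2)(c3ccccc3)C(C)(C)C)C(=O)[C@H](OC(=O)CBr)C1
F6 | step 8 | triphenylphosphonium bromide from F5 | COC(=O)C1=C[C@H](O[Si](c2ccccc2)(c3ccccc3)C(C)(C)C)C(=O)[C@H](OC(=O)C[P+](c4ccccc4)(c5ccccc5)c6ccccc6)C1.[Br-]
F7 | step 21 | geranyl chloride | ClC/C=C(\C)CCC=C(C)C
F8 | step 21 | geranylbarium chloride | Cl[Ba]C/C=C(\C)CCC=C(C)C
F9 | step 12 | Weinreb amide from lactone 12 (C5–OH β, C6–OH α free) | COC(=O)C1=C[C@H](O[Si](c2ccccc2)(c3ccccc3)C(C)(C)C)[C@](O)([C@@H](O[Si](C)(C)C(C)(C)C)C(=O)N(C)OC)[C@H](O)C1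
F10 | step 12 | C6 mesylate of F9 | COC(=O)C1=C[C@H](O[Si](c2ccccc2)(c3ccccc3)C(C)(C)C)[C@](O)([C@@H](O[Si](C)(C)C(C)(C)C)C(=O)N(C)OC)[C@H](OS(C)(=O)=O)C1
F11 | step 12 | β-epoxy Weinreb amide | COC(=O)C1=C[C@H](O[Si](c3ccccc3)(c4ccccc4)C(C)(C)C)[C@@]2([C@@H](O[Si](C)(C)C(C)(C)C)C(=O)N(C)OC)O[C@H]2C1
F12 | step 12 | β-epoxy aldehyde with free C7 alcohol | OCC1=C[C@H](O[Si](c3ccccc3)(c4ccccc4)C(C)(C)C)[C@@]2([C@@H](O[Si](C)(C)C(C)(C)C)C=O)O[C@H]2C1
F13 | step 12 | β-epoxy (E)-enoate with free C7 alcohol | OCC1=C[C@H](O[Si](c3ccccc3)(c4ccccc4)C(C)(C)C)[C@@]2([C@@H](O[Si](C)(C)C(C)(C)C)/C=C(\C)C(=O)OCC)O[C@H]2C1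
A1 | alternative 1 | epoxycyclohexenol with free C4 hydroxyl, C1 p-methoxybenzyl ether and silylated C1' | CC(=O)OCC1=C[C@H](O)[C@@]2([C@@H](O[Si](CC)(CC)CC)/C=C(\C)CC/C=C(\C)CCC=C(C)C)O[C@H]2[C@@H]1OCc3ccc(OC)cc3
A2 | alternative 1 | open-chain (Z)-iodoalkene epoxy aldehyde | I/C=C(/COC(C)=O)[C@@H](OCc1ccc(OC)cc1)[C@@H]2O[C@@]2(C=O)[C@@H](O[Si](CC)(CC)CC)/C=C(\C)CC/C=C(\C)CCC=C(C)C
A3 | alternative 2 | 4-hydroxycyclohex-2-enone 5,6-cyclic carbonate with C7 acetate and silylated chain | CC(=O)OCC1=C[C@H](O)[C@@]2([C@@H](O[Si](C)(C)C(C)(C)C)/C=C(\C)CC/C=C(\C)CCC=C(C)C)OC(=O)O[C@H]2C1=O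
A4 | alternative 2 | 3-(acetoxymethyl)-2-(tert-butyldimethylsilyloxy)furan | CC(=O)OCc1ccoc1O[Si](C)(C)C(C)(C)C
A5 | alternative 2 | 4-substituted 1,3-dioxol-2-one carrying the silylated chain | O=C1OC=C(O1)[C@@H](O[Si](C)(C)C(C)(C)C)/C=C(\C)CC/C=C(\C)CCC=C(C)C
A6 | alternative 3 | ethyl epoxycyclohexenol carboxylate (one C1 epimer) | CCOC(=O)C1=C[C@H](O[Si](C)(C)C(C)(C)C)[C@@]2([C@@H](O[Si](CC)(CC)CC)/C=C(\C)CC/C=C(\C)CCC=C(C)C)O[C@H]2[C@@H]1O
A7 | alternative 3 | open-chain γ-silyloxy enoate epoxy aldehyde | CCOC(=O)/C=C/[C@H](O[Si](C)(C)C(C)(C)C)[C@@]2([C@@H](O[Si](CC)(CC)CC)/C=C(\C)CC/C=C(\C)CCC=C(C)C)O[C@H]2C=O
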